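**Retrosynthetic overview**
- The C6–C6' biaryl bond is cut to two C4-epimeric halves, bromide 14 (3,4-trans) and boronate 15 (3,4-cis), joined by Suzuki–Miyaura coupling. Each ring carries only one ortho substituent, so no atropisomer arises.
- Both halves come from one ketone 12: hydride reduction sets 4R (all-cis, 13), and SN1 exchange at C4 anti to O3 turns 13 into its 4S epimer 14.
- Ring C (O1–C2–C3–C4–C4a–C8a) is not closed directly. It arises from the seven-membered 1,3-benzodioxepine ring O1–C2–O3–C3–C4–C4a–C8a by a 1,2-shift of C2 from O3 to C3 (ring contraction), which makes the C2–C3 bond and both of its stereocentres.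
- Enabling feature: C2 (aryl-substituted, bonded to O1) is at the acetal level, and C3 is the oxygen-bearing α-carbon of the C4 aryl ketone. O3 can therefore serve first as acetal partner and leaving group, then as the 3-hydroxyl.
- Ring order: ring A (gallacetophenone) → seven-membered acetal ring → ring C by contraction → biaryl.

Key step: step 6

Assumption: the sense of induction of the chiral acid in step 6 cannot be assigned in advance; the catalyst antipode that delivers (2R,3S)-12 is the one used.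

**Route**

Step 1
Reactants: 1 1-(2,3,4-trihydroxyphenyl)ethan-1-one (gallacetophenone)
Product: 2 1-[3,4-bis(benzyloxy)-2-hydroxyphenyl]ethan-1-one
Conditions: BnBr (2.1 equiv), K2CO3, DMF, 25 °C
Reagents that add atoms: benzyl bromide, BrCc1ccccc1
Why: Williamson etherification; the 2-OH is hydrogen-bonded to the carbonyl and least nucleophilic, so two equivalents of benzyl bromide should etherify O3 and O4 only.

Step 2
Reactants: 2 1-[3,4-bis(benzyloxy)-2-hydroxyphenyl]ethan-1-one
Product: 3 1-[3,4-bis(benzyloxy)-5-bromo-2-hydroxyphenyl]ethan-1-one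
Conditions: NBS (1.05 equiv), MeCN, 0 → 25 °C
Reagents that add atoms: N-bromosuccinimide, O=C1CCC(=O)N1Br
Why: Electrophilic aromatic bromination; C5 is para to the free phenol and ortho to a benzyloxy group, whereas C6 lies next to the deactivating acyl group.

Step 3
Reactants: 3 1-[3,4-bis(benzyloxy)-5-bromo-2-hydroxyphenyl]ethan-1-one
Product: 6 1-[3,4-bis(benzyloxy)-5-bromo-2-hydroxyphenyl]-2-hydroxyethan-1-one, via bis-silyl enol ether 4 (not isolated), via α-silyloxy ketone 5 (not isolated)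
Conditions: TMSOTf (2.3 equiv), Et3N, CH2Cl2, 0 °C; mCPBA, NaHCO3, −20 °C; 1 M HCl, THF
Reagents that add atoms: mCPBA, O=C(OO)c1cccc(Cl)c1
Why: Rubottom oxidation; double silylation masks the phenol and forms the silyl enol ether, epoxidation with 1,4-silyl shift gives the α-silyloxy ketone, and mild acid frees both hydroxyls without exposing a phenoxide next to a leaving group.

Step 4
Reactants: 6 1-[3,4-bis(benzyloxy)-5-bromo-2-hydroxyphenyl]-2-hydroxyethan-1-one; 7 4-(benzyloxy)benzaldehyde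
Product: 9 racemic 8,9-bis(benzyloxy)-2-[4-(benzyloxy)phenyl]-7-bromo-4H-benzo[d][1,3]dioxepin-5-one, via dimethyl acetal 8 (not isolated)
Conditions: 7, HC(OMe)3, PPTS (cat.), MeOH, 25 °C, evaporate; then 6, PPTS (cat.), toluene, 70 °C, 200 mbar
Reagents that add atoms: none
Why: Acid-catalysed transacetalization driven by removal of methanol; the primary hydroxyl and the phenol bridge the aldehyde carbon and close the seven-membered O,O-acetal ring (acetal centre racemic).

Step 5
Reactants: 9 racemic 8,9-bis(benzyloxy)-2-[4-(benzyloxy)phenyl]-7-bromo-4H-benzo[d][1,3]dioxepin-5-one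
Product: 10 racemic 8,9-bis(benzyloxy)-2-[4-(benzyloxy)phenyl]-7-bromo-5-[(tert-butyldimethylsilyl)oxy]-2H-benzo[d][1,3]dioxepine
Conditions: KN(SiMe3)2, THF, −78 °C; t-BuMe2SiCl, −78 → −20 °C
Reagents that add atoms: tert-butyldimethylsilyl chloride, CC(C)(C)[Si](C)(C)Cl
Why: Kinetic enolate O-silylation; only C4 carries enolizable hydrogens, and the ring fixes the enol geometry with O3 cis to the arene carbon.

Step 6
Reactants: 10 racemic 8,9-bis(benzyloxy)-2-[4-(benzyloxy)phenyl]-7-bromo-5-[(tert-butyldimethylsilyl)oxy]-2H-benzo[d][1,3]dioxepine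
Product: 12 (2R,3S)-7,8-bis(benzyloxy)-2-[4-(benzyloxy)phenyl]-6-bromo-3-[(tert-butyldimethylsilyl)oxy]chroman-4-one (2,3-cis), via oxocarbenium ion pair 11 (not isolated)
Conditions: confined chiral imidodiphosphorimidate (IDPi) Brønsted acid (5 mol %), toluene/CH2Cl2, −60 °C
Reagents that add atoms: none
Why: Proposed new method: the silylated form of the chiral acid (formed by protodesilylation of a trace of 10) silylates enol-ether oxygen O3, the C2–O3 bond ionizes to the aryl-stabilized E-oxocarbenium ion O1=C2 paired with the chiral anion (11), the released 1,2-bis(silyloxy)alkene attacks C2 through dioxepine C4 (the later C3), and the silyl group on the new carbonyl oxygen returns to the anion. The closest known reaction types are the Petasis–Ferrier and 1,3-dioxepine [1,3] O-to-C rearrangements and counteranion-directed Mukaiyama additions to oxocarbenium ions; here it is a [1,2] variant in which the nucleophilic carbon is the one that carried the leaving oxygen. Ring C closes in a 6-(enolendo)-endo-trig mode, formally a 1,2-shift of C2 from O3 to the adjacent carbon that contracts the seven-membered ring to the six-membered one. At C2 the E-oxocarbenium geometry places the aryl group equatorial and the chiral anion selects the face; the acetal centre of racemic 10 is erased on ionization, so both enantiomers converge (dynamic kinetic asymmetric transformation). At C3 the enol geometry locked by the seven-membered ring (O3 cis to the arene carbon) forces O3 axial in the half-chair transition state, cis to the aryl group. The step needs C–C bonding through C4 and not C5 (secured because attack by C4 leaves a silyloxocarbenium ion conjugated to the electron-rich arene and closes a six- instead of a five-membered ring), productive C2–O3 over C2–O1 ionization (the latter can only return to 10), and survival of the kinetic cis product (low temperature, no base, O3 silylated).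

Step 7
Reactants: 12 (2R,3S)-7,8-bis(benzyloxy)-2-[4-(benzyloxy)phenyl]-6-bromo-3-[(tert-butyldimethylsilyl)oxy]chroman-4-one
Product: 13 (2R,3R,4R)-7,8-bis(benzyloxy)-2-[4-(benzyloxy)phenyl]-6-bromo-3-[(tert-butyldimethylsilyl)oxy]chroman-4-ol (2,3-cis-3,4-cis)
Conditions: NaBH4, THF/MeOH (4:1), −40 °C
Reagents that add atoms: none
Why: Borohydride reduction; axial hydride attack anti to the axial 3-silyloxy group (aryl equatorial) should give the equatorial 4-OH cis to O3, i.e. 4R.

Step 8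
Reactants: 13 (2R,3R,4R)-7,8-bis(benzyloxy)-2-[4-(benzyloxy)phenyl]-6-bromo-3-[(tert-butyldimethylsilyl)oxy]chroman-4-ol
Product: 14 (2R,3R,4S)-7,8-bis(benzyloxy)-2-[4-(benzyloxy)phenyl]-6-bromo-3-[(tert-butyldimethylsilyl)oxy]chroman-4-ol (2,3-cis-3,4-trans)
Conditions: CSA (10 mol %), THF/H2O (5:1), 25 °C, to equilibrium; unchanged 13 is recovered for step 9
Reagents that add atoms: water, O
Why: SN1 exchange at C4 through the benzylic cation stabilized by the para 7-benzyloxy group and O1; water should add quasi-axially anti to the axial 3-silyloxy group, giving the trans-diaxial 4S alcohol, which is also the more stable epimer (the usual 4-substitution course of 2,3-cis flavans).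

Step 9
Reactants: 13 (2R,3R,4R)-7,8-bis(benzyloxy)-2-[4-(benzyloxy)phenyl]-6-bromo-3-[(tert-butyldimethylsilyl)oxy]chroman-4-ol
Product: 15 (2R,3R,4R)-7,8-bis(benzyloxy)-2-[4-(benzyloxy)phenyl]-3-[(tert-butyldimethylsilyl)oxy]-6-(4,4,5,5-tetramethyl-1,3,2-dioxaborolan-2-yl)chroman-4-ol
Conditions: B2pin2, Pd(dppf)Cl2 (5 mol %), KOAc, 1,4-dioxane, 85 °C
Reagents that add atoms: bis(pinacolato)diboron, CC1(C)OB(OC1(C)C)B1OC(C)(C)C(C)(C)O1
Why: Miyaura borylation of the aryl bromide; the weak acetate base should leave the secondary alcohol, silyl ether and stereocentres untouched.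

Step 10
Reactants: 14 (2R,3R,4S)-7,8-bis(benzyloxy)-2-[4-(benzyloxy)phenyl]-6-bromo-3-[(tert-butyldimethylsilyl)oxy]chroman-4-ol; 15 (2R,3R,4R)-7,8-bis(benzyloxy)-2-[4-(benzyloxy)phenyl]-3-[(tert-butyldimethylsilyl)oxy]-6-(4,4,5,5-tetramethyl-1,3,2-dioxaborolan-2-yl)chroman-4-ol
Product: 16 (2R,3R,4S,2'R,3'R,4'R)-7,7',8,8'-tetrakis(benzyloxy)-2,2'-bis[4-(benzyloxy)phenyl]-3,3'-bis[(tert-butyldimethylsilyl)oxy]-[6,6'-bichromane]-4,4'-diol
Conditions: Pd(OAc)2 (5 mol %), SPhos (10 mol %), K3PO4, toluene/H2O (10:1), 70 °C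
Reagents that add atoms: none
Why: Suzuki–Miyaura cross-coupling; the biaryl has one ortho alkoxy group per ring, which a dialkylbiarylphosphine ligand handles readily, and no stereocentre is involved.

Step 11
Reactants: 16 (2R,3R,4S,2'R,3'R,4'R)-7,7',8,8'-tetrakis(benzyloxy)-2,2'-bis[4-(benzyloxy)phenyl]-3,3'-bis[(tert-butyldimethylsilyl)oxy]-[6,6'-bichromane]-4,4'-diol
Product: 17 (2R,3R,4S,2'R,3'R,4'R)-7,7',8,8'-tetrakis(benzyloxy)-2,2'-bis[4-(benzyloxy)phenyl]-[6,6'-bichromane]-3,3',4,4'-tetrol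
Conditions: Bu4NF, AcOH, THF, 0 → 25 °C
Reagents that add atoms: none
Why: Fluoride desilylation; buffering with acetic acid keeps the medium near neutral, so the acid-labile C4 carbinols should not ionize.

Step 12
Reactants: 17 (2R,3R,4S,2'R,3'R,4'R)-7,7',8,8'-tetrakis(benzyloxy)-2,2'-bis[4-(benzyloxy)phenyl]-[6,6'-bichromane]-3,3',4,4'-tetrol
Product: 18 (2R,3R,4R,2'R,3'R,4'S)-2,2'-bis(4-hydroxyphenyl)-[6,6'-bichromane]-3,3',4,4',7,7',8,8'-octol (CNP0121763.1)
Conditions: H2 (1 atm), Pd(OH)2/C, NaHCO3 (solid), THF/MeOH, 25 °C; filtration under argon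
Reagents that add atoms: none
Why: Hydrogenolysis of aryl benzyl ethers; under neutral, acid-free conditions these should cleave much faster than the secondary benzylic C4–OH bonds, as in debenzylations that leave para-hydroxybenzylic alcohols intact.

**Compound list**

1 | 1-(2,3,4-trihydroxyphenyl)ethan-1-one (gallacetophenone) | CC(=O)c1ccc(O)c(O)c1O | starting material
2 | 1-[3,4-bis(benzyloxy)-2-hydroxyphenyl]ethan-1-one | CC(=O)c1ccc(OCc2ccccc2)c(OCc2ccccc2)c1O | intermediate
3 | 1-[3,4-bis(benzyloxy)-5-bromo-2-hydroxyphenyl]ethan-1-one | CC(=O)c1cc(Br)c(OCc2ccccc2)c(OCc2ccccc2)c1O | intermediate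
4 | {1-[3,4-bis(benzyloxy)-5-bromo-2-(trimethylsilyloxy)phenyl]ethenyloxy}trimethylsilane (bis-silyl enol ether) | C=C(O[Si](C)(C)C)c1cc(Br)c(OCc2ccccc2)c(OCc2ccccc2)c1O[Si](C)(C)C | intermediate
5 | 1-[3,4-bis(benzyloxy)-5-bromo-2-(trimethylsilyloxy)phenyl]-2-(trimethylsilyloxy)ethan-1-one | O=C(CO[Si](C)(C)C)c1cc(Br)c(OCc2ccccc2)c(OCc2ccccc2)c1O[Si](C)(C)C | intermediate
6 | 1-[3,4-bis(benzyloxy)-5-bromo-2-hydroxyphenyl]-2-hydroxyethan-1-one | O=C(CO)c1cc(Br)c(OCc2ccccc2)c(OCc2ccccc2)c1O | intermediate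
7 | 4-(benzyloxy)benzaldehyde | O=Cc1ccc(OCc2ccccc2)cc1 | starting material
8 | 1-(benzyloxy)-4-(dimethoxymethyl)benzene | COC(OC)c1ccc(OCc2ccccc2)cc1 | intermediate
9 | racemic 8,9-bis(benzyloxy)-2-[4-(benzyloxy)phenyl]-7-bromo-4H-benzo[d][1,3]dioxepin-5-one | O=C1COC(c2ccc(OCc3ccccc3)cc2)Oc2c(OCc3ccccc3)c(OCc3ccccc3)c(Br)cc21 | intermediate
10 | racemic 8,9-bis(benzyloxy)-2-[4-(benzyloxy)phenyl]-7-bromo-5-[(tert-butyldimethylsilyl)oxy]-2H-benzo[d][1,3]dioxepine | CC(C)(C)[Si](C)(C)OC1=COC(c2ccc(OCc3ccccc3)cc2)Oc2c(OCc3ccccc3)c(OCc3ccccc3)c(Br)cc21 | intermediate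
11 | ring-opened E-oxocarbenium ion carrying the E-1,2-bis(silyloxy)alkene (cation of the ion pair with the chiral acid anion) | CC(C)(C)[Si](C)(C)O/C=C(/O[Si](C)(C)C(C)(C)C)c1cc(Br)c(OCc2ccccc2)c(OCc2ccccc2)c1/[O+]=C/c1ccc(OCc2ccccc2)cc1 | intermediate
12 | (2R,3S)-7,8-bis(benzyloxy)-2-[4-(benzyloxy)phenyl]-6-bromo-3-[(tert-butyldimethylsilyl)oxy]chroman-4-one | O=C1c2cc(Br)c(OCc3ccccc3)c(OCc3ccccc3)c2O[C@H](c2ccc(OCc3ccccc3)cc2)[C@@H]1O[Si](C)(C)C(C)(C)C | intermediate
13 | (2R,3R,4R)-7,8-bis(benzyloxy)-2-[4-(benzyloxy)phenyl]-6-bromo-3-[(tert-butyldimethylsilyl)oxy]chroman-4-ol | O[C@@H]1c2cc(Br)c(OCc3ccccc3)c(OCc3ccccc3)c2O[C@H](c2ccc(OCc3ccccc3)cc2)[C@@H]1O[Si](C)(C)C(C)(C)C | intermediate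
14 | (2R,3R,4S)-7,8-bis(benzyloxy)-2-[4-(benzyloxy)phenyl]-6-bromo-3-[(tert-butyldimethylsilyl)oxy]chroman-4-ol | O[C@H]1c2cc(Br)c(OCc3ccccc3)c(OCc3ccccc3)c2O[C@H](c2ccc(OCc3ccccc3)cc2)[C@@H]1O[Si](C)(C)C(C)(C)C | intermediate
15 | (2R,3R,4R)-7,8-bis(benzyloxy)-2-[4-(benzyloxy)phenyl]-3-[(tert-butyldimethylsilyl)oxy]-6-(4,4,5,5-tetramethyl-1,3,2-dioxaborolan-2-yl)chroman-4-ol | O[C@@H]1c2cc(B3OC(C)(C)C(C)(C)O3)c(OCc3ccccc3)c(OCc3ccccc3)c2O[C@H](c2ccc(OCc3ccccc3)cc2)[C@@H]1O[Si](C)(C)C(C)(C)C | intermediate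
16 | (2R,3R,4S,2'R,3'R,4'R)-7,7',8,8'-tetrakis(benzyloxy)-2,2'-bis[4-(benzyloxy)phenyl]-3,3'-bis[(tert-butyldimethylsilyl)oxy]-[6,6'-bichromane]-4,4'-diol | O[C@H]1c2cc(-c3cc4c(c(OCc5ccccc5)c3OCc3ccccc3)O[C@H](c3ccc(OCc5ccccc5)cc3)[C@H](O[Si](C)(C)C(C)(C)C)[C@@H]4O)c(OCc3ccccc3)c(OCc3ccccc3)c2O[C@H](c2ccc(OCc3ccccc3)cc2)[C@@H]1O[Si](C)(C)C(C)(C)C | intermediate
17 | (2R,3R,4S,2'R,3'R,4'R)-7,7',8,8'-tetrakis(benzyloxy)-2,2'-bis[4-(benzyloxy)phenyl]-[6,6'-bichromane]-3,3',4,4'-tetrol | O[C@H]1c2cc(-c3cc4c(c(OCc5ccccc5)c3OCc3ccccc3)O[C@H](c3ccc(OCc5ccccc5)cc3)[C@H](O)[C@@H]4O)c(OCc3ccccc3)c(OCc3ccccc3)c2O[C@H](c2ccc(OCc3ccccc3)cc2)[C@@H]1O | intermediate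
18 | (2R,3R,4R,2'R,3'R,4'S)-2,2'-bis(4-hydroxyphenyl)-[6,6'-bichromane]-3,3',4,4',7,7',8,8'-octol (CNP0121763.1) | Oc1ccc([C@H]2Oc3c(cc(-c4cc5c(c(O)c4O)O[C@H](c4ccc(O)cc4)[C@H](O)[C@H]5O)c(O)c3O)[C@@H](O)[C@H]2O)cc1 | target

**Step count**
Total: 12 steps. Longest linear sequence: 11 steps (1–7, 9, 10, 11, 12; step 8 is the one-step branch from 13 to 14).

**Steps most likely to fail**

1. Step 6 (proposed new method). What may go wrong: C–C bonding through C5 instead of C4 (five-membered ring), closure through a boat-like transition state leading to the 2,3-trans series, or poor face control by the chiral anion. Fallback (known chemistry, sets out from 3 and 7, comes back at 13): Claisen–Schmidt condensation of 3 with 7 (KOH, EtOH, 25 °C) should give the (E)-chalcone F1. Algar–Flynn–Oyamada oxidation (H2O2, NaOH, MeOH/THF, 0 °C) should give the flavonol F2, and silylation (t-BuMe2SiCl, imidazole, DMF) the 3-silyloxyflavone F3. Conjugate reduction with LiBH(s-Bu)3 (THF, −78 °C) and protonation of the enolate with AcOH at −78 °C, anti to the C2 aryl group, should give the racemic 2,3-cis ketone F4. Asymmetric transfer hydrogenation of F4 with RuCl(p-cymene)[(S,S)-TsDPEN] in HCO2H/Et3N, run as a kinetic resolution to about half conversion, should reduce only the (2R,3S) enantiomer from the face anti to O3 and give 13; the unreacted (2S,3R) ketone is separated.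

2. Step 4. What may go wrong: an unfavourable equilibrium for closing the seven-membered aryl alkyl acetal, with open-chain mixed acetals and oligomers accumulating, or acid-induced decay of the α-hydroxy ketone. Fallback (sets out from 6, comes back at 9): 6 is silylated again to the bis-silyl ether 5 (Me3SiCl, Et3N, CH2Cl2), and 5 is treated with 7 and TMSOTf (5 mol %) in CH2Cl2 at −78 °C. This silyl-transfer acetalization is irreversible and independent of the acetal equilibrium; it makes no new compound (F0).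

3. Step 8. What may go wrong: incomplete equilibration, E1 loss of the C3 hydrogen to the enol ether, Friedel–Crafts self-condensation of the C4 cation, or silyl loss. Fallback (sets out from 13, comes back at 14): Mitsunobu inversion of 13 with 4-nitrobenzoic acid, PPh3 and DIAD (THF, 0 °C) should give the inverted (2R,3S,4S) 4-nitrobenzoate F5, and methanolysis (K2CO3, MeOH, 0 °C) should release 14.

Further compounds
F1 | step 6 | (E)-1-[3,4-bis(benzyloxy)-5-bromo-2-hydroxyphenyl]-3-[4-(benzyloxy)phenyl]prop-2-en-1-one | O=C(/C=C/c1ccc(OCc2ccccc2)cc1)c1cc(Br)c(OCc2ccccc2)c(OCc2ccccc2)c1O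
F2 | step 6 | 7,8-bis(benzyloxy)-2-[4-(benzyloxy)phenyl]-6-bromo-3-hydroxy-4H-chromen-4-one | O=c1c(O)c(-c2ccc(OCc3ccccc3)cc2)oc2c(OCc3ccccc3)c(OCc3ccccc3)c(Br)cc12
F3 | step 6 | 7,8-bis(benzyloxy)-2-[4-(benzyloxy)phenyl]-6-bromo-3-[(tert-butyldimethylsilyl)oxy]-4H-chromen-4-one | O=c1c(O[Si](C)(C)C(C)(C)C)c(-c2ccc(OCc3ccccc3)cc2)oc2c(OCc3ccccc3)c(OCc3ccccc3)c(Br)cc12
F4 | step 6 | racemic 2,3-cis-7,8-bis(benzyloxy)-2-[4-(benzyloxy)phenyl]-6-bromo-3-[(tert-butyldimethylsilyl)oxy]chroman-4-one (both enantiomers) | O=C1c2cc(Br)c(OCc3ccccc3)c(OCc3ccccc3)c2O[C@H](c2ccc(OCc3ccccc3)cc2)[C@@H]1O[Si](C)(C)C(C)(C)C.O=C1c2cc(Br)c(OCc3ccccc3)c(OCc3ccccc3)c2O[C@@H](c2ccc(OCc3ccccc3)cc2)[C@H]1O[Si](C)(C)C(C)(C)C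
F0 | step 4 | none | none
F5 | step 8 | (2R,3S,4S)-7,8-bis(benzyloxy)-2-[4-(benzyloxy)phenyl]-6-bromo-3-[(tert-butyldimethylsilyl)oxy]chroman-4-yl 4-nitrobenzoate | O=C(O[C@H]1c2cc(Br)c(OCc3ccccc3)c(OCc3ccccc3)c2O[C@H](c2ccc(OCc3ccccc3)cc2)[C@@H]1O[Si](C)(C)C(C)(C)C)c1ccc([N+](=O)[O-])cc1
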